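The route rests on cutting the bond between the ketone carbon (C1 of the nonanone chain) and the carbon of ring A (the 2-hydroxy-6-methoxyphenyl ring) that lies between C–OH and C–OMe. This contiguous OH, acyl, OMe triad on three neighbouring ring atoms is the footprint of 3-methoxybenzyne. The aryne inserts into the acyl C–O bond of a carboxylic acid, so the phenol C–O bond and the aryl–carbonyl C–C bond arise in one operation, the methoxy group steering the acyl group to its own side. The precursors are a 9-arylnonanoic acid, its ring B (4-hydroxyphenyl) phenol masked as a MOM ether, and a 2-silylaryl triflate. Methanolic acid in the same flask releases the target.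

Key step: step 2

Remark on the chemistry: the target has no stereocentre and no alkene geometry, so no configuration has to be set; 9-BBN is counted as its monomer.

Step 1
Reactants: 1 non-8-enoic acid; 2 9-borabicyclo[3.3.1]nonane (9-BBN); 3 1-bromo-4-(methoxymethoxy)benzene
Product: 5 9-[4-(methoxymethoxy)phenyl]nonanoic acid, via bis-boryl adduct 4 (not isolated)
Conditions: 2 (2.2 equiv), THF, 0 °C to rt; then 3, PdCl2(dppf) (3 mol %), aq. NaOH (3 M), THF, 65 °C; cold 1 M HCl to pH 4
Reagents that add atoms: none
Why: 9-BBN spends one equivalent on the acidic proton (the acyloxyborane so formed is reduced far more slowly than a terminal alkene is hydroborated) and the second equivalent adds anti-Markovnikov to the alkene, after which hydroxide frees the carboxylate, turns the primary B-alkyl group of 4 into a borate and allows a B-alkyl Suzuki-Miyaura coupling with aryl bromide 3 on zerovalent palladium, the wide-bite-angle dppf ligand favouring reductive elimination over beta-hydride elimination and the MOM acetal being inert to base.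

Step 2
Reactants: 5 9-[4-(methoxymethoxy)phenyl]nonanoic acid; 6 3-methoxy-2-(trimethylsilyl)phenyl trifluoromethanesulfonate
Product: 10 1-(2-hydroxy-6-methoxyphenyl)-9-(4-hydroxyphenyl)nonan-1-one (target), via 3-methoxybenzyne 7 (not isolated), via aryl anion 8 (not isolated), via MOM ketone 9 (not isolated)
Conditions: 6 (1.3 equiv), CsF (4 equiv), THF, 125 °C, sealed tube; filter through Celite; then MeOH, aq. HCl (2 M), 50 °C
Reagents that add atoms: none
Why: Fluoride strips the silyl group from 6 and triflate leaves to give 3-methoxybenzyne 7; the caesium carboxylate of 5 adds through oxygen to the aryne carbon meta to OMe, and the aryl anion 8 so formed, which sits between OMe and the acyloxy group, attacks its own ester carbonyl and releases the phenoxide, so that the aryne has inserted into the acyl C–O bond and the ring A C–O bond and the aryl–carbonyl C–C bond are made in one operation. The closest known reaction type is the fluoride-induced insertion of arynes into the C–O bond of carboxylic acids to give ortho-hydroxyaryl ketones, in mechanism an anionic ortho-Fries 1,3-acyl shift. No ring is closed in the product and no stereocentre is formed; the acyl shift only passes through a strained four-membered tetrahedral transition structure (4-exo-trig attack). The step needs attack of oxygen at the distal aryne carbon, and the methoxy group of 7 secures it, because its inductive pull distorts the triple bond so that the distal carbon is the more linear and electrophilic one, the negative charge builds up on the carbon next to oxygen, and the proximal carbon is also the more hindered. It also needs the acyl shift to outrun protonation of 8, which is favoured by aprotic THF, the high temperature, excess CsF (the acid is present as its carboxylate) and the MOM mask on the ring B phenol (no second O-nucleophile or proton source). Methanolic HCl then cleaves the aryl MOM acetal of 9 by transacetalization to dimethoxymethane, conditions that should leave the hydrogen-bonded ketone, the aryl methyl ether and both phenols untouched.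

Compound list
1 | non-8-enoic acid | C=CCCCCCCC(=O)O | starting material
2 | 9-borabicyclo[3.3.1]nonane (9-BBN, monomer) | B1C2CCCC1CCC2 | starting material
3 | 1-bromo-4-(methoxymethoxy)benzene | COCOc1ccc(Br)cc1 | starting material
4 | 9-borabicyclo[3.3.1]nonan-9-yl 9-(9-borabicyclo[3.3.1]nonan-9-yl)nonanoate (bis-boryl adduct) | O=C(CCCCCCCCB1C2CCCC1CCC2)OB1C2CCCC1CCC2 | intermediate
5 | 9-[4-(methoxymethoxy)phenyl]nonanoic acid | COCOc1ccc(CCCCCCCCC(=O)O)cc1 | intermediate
6 | 3-methoxy-2-(trimethylsilyl)phenyl trifluoromethanesulfonate | COc1cccc(OS(=O)(=O)C(F)(F)F)c1[Si](C)(C)C | starting material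
7 | 3-methoxybenzyne (1-methoxy-2,3-didehydrobenzene) | COC1=CC=CC#C1 | intermediate
8 | caesium 2-methoxy-6-({9-[4-(methoxymethoxy)phenyl]nonanoyl}oxy)benzen-1-ide (aryl anion between OMe and the acyloxy group) | [Cs+].COCOc1ccc(CCCCCCCCC(=O)Oc2cccc(OC)[c-]2)cc1 | intermediate
9 | 1-(2-hydroxy-6-methoxyphenyl)-9-[4-(methoxymethoxy)phenyl]nonan-1-one (MOM ketone) | COCOc1ccc(CCCCCCCCC(=O)c2c(O)cccc2OC)cc1 | intermediate
10 | 1-(2-hydroxy-6-methoxyphenyl)-9-(4-hydroxyphenyl)nonan-1-one | COc1cccc(O)c1C(=O)CCCCCCCCc1ccc(O)cc1 | target

Total step count: 2
Longest linear sequence: 2 steps (1 to 5 to 10)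

Steps most likely to fail. The route has only two steps, so both are ranked, and step 2 is entered once for each of its two stages.

1. Step 2, insertion stage.
- What may go wrong: the aryl anion may be protonated before the acyl shift, so that plain O-arylation results. The proton could come from free acid, from bifluoride, or by internal transfer from the alpha-methylene group. The product phenoxide may also be arylated a second time by excess aryne, and regioselectivity may erode at 125 °C.
- Fallback: it sets out from 5 and comes back at 10. It replaces the aryne by a directed ortho-lithiation and forms the same aryl–carbonyl bond by addition to a Weinreb amide.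
- Acid 5 is activated with 1,1'-carbonyldiimidazole (CDI, CH2Cl2, rt) to 1-{9-[4-(methoxymethoxy)phenyl]nonanoyl}imidazole F1. In the same flask, N,O-dimethylhydroxylamine hydrochloride converts it into N-methoxy-N-methyl-9-[4-(methoxymethoxy)phenyl]nonanamide F2.
- 3-Methoxyphenol is protected (MOMCl, i-Pr2NEt, CH2Cl2, 0 °C) as 1-methoxy-3-(methoxymethoxy)benzene F3. n-BuLi (THF, 0 °C) deprotonates this at the carbon between the two oxygen substituents to give [2-methoxy-6-(methoxymethoxy)phenyl]lithium F4.
- F4 adds to F2 (THF, −78 to 0 °C, cold dilute HCl quench) to give 1-[2-methoxy-6-(methoxymethoxy)phenyl]-9-[4-(methoxymethoxy)phenyl]nonan-1-one F5. HCl in MeOH (50 °C) then removes both MOM groups to give 10.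

2. Step 1.
- What may go wrong: active borane may be lost to the carboxyl group. Transmetalation from the hindered borate onto an electron-rich arylpalladium species may be slow, with beta-hydride elimination or protodeboronation taking over. The MOM group may be partly lost during acidification.
- Fallback: it sets out from 3 and comes back at 5. It uses an sp–sp2 coupling followed by saturation, with no borane.
- Bromide 3 and commercial non-8-ynoic acid (C#CCCCCCCC(=O)O) undergo Sonogashira coupling (PdCl2(PPh3)2, CuI, Et3N, DMF, 80 °C) to give 9-[4-(methoxymethoxy)phenyl]non-8-ynoic acid F6.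
- Hydrogenation (H2, Pd/C, EtOAc, rt), to which the MOM ether and the acid are inert, gives 5.

3. Step 2, acetal cleavage stage.
- What may go wrong: acetal cleavage may be incomplete in a crude mixture buffered by residual fluoride salts. The electron-rich phenol rings may also be alkylated by the released formaldehyde equivalent.
- Fallback: it sets out from 4 and comes back at 10. It replaces the acid-labile mask by a benzyl ether that is removed reductively from a purified intermediate.
- Adduct 4 (from 1 and 2 as in step 1) is coupled under the same palladium catalysis with commercial 1-(benzyloxy)-4-bromobenzene (Brc1ccc(OCc2ccccc2)cc1) to give 9-[4-(benzyloxy)phenyl]nonanoic acid F7.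
- Insertion of aryne 7, released from 6 with CsF in THF at 125 °C, gives 9-[4-(benzyloxy)phenyl]-1-(2-hydroxy-6-methoxyphenyl)nonan-1-one F8, which is isolated.
- Hydrogenolysis (H2, Pd/C, EtOAc, rt) gives 10, the hindered, hydrogen-bonded ketone being expected to resist reduction.

Further compounds
F1 | step 2 | 1-{9-[4-(methoxymethoxy)phenyl]nonanoyl}imidazole | COCOc1ccc(CCCCCCCCC(=O)n2ccnc2)cc1
F2 | step 2 | N-methoxy-N-methyl-9-[4-(methoxymethoxy)phenyl]nonanamide | COCOc1ccc(CCCCCCCCC(=O)N(C)OC)cc1
F3 | step 2 | 1-methoxy-3-(methoxymethoxy)benzene | COCOc1cccc(OC)c1
F4 | step 2 | [2-methoxy-6-(methoxymethoxy)phenyl]lithium | [Li]c1c(OC)cccc1OCOC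
F5 | step 2 | 1-[2-methoxy-6-(methoxymethoxy)phenyl]-9-[4-(methoxymethoxy)phenyl]nonan-1-one | COCOc1ccc(CCCCCCCCC(=O)c2c(OC)cccc2OCOC)cc1
F6 | step 1 | 9-[4-(methoxymethoxy)phenyl]non-8-ynoic acid | COCOc1ccc(C#CCCCCCCC(=O)O)cc1
F7 | step 2 | 9-[4-(benzyloxy)phenyl]nonanoic acid | O=C(O)CCCCCCCCc1ccc(OCc2ccccc2)cc1
F8 | step 2 | 9-[4-(benzyloxy)phenyl]-1-(2-hydroxy-6-methoxyphenyl)nonan-1-one | COc1cccc(O)c1C(=O)CCCCCCCCc1ccc(OCc2ccccc2)cc1
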